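**Plan**

- Retrosynthesis: the two aryl C3′–O bonds (one in each catechol ring) are cut first, leaving two 4′-hydroxycinnamoyl rings. Then come the O–allyl protecting bonds, the two enoate ester C–O bonds at O3 and O5, and the succinate ester C–O bond at O4, back to (−)-quinic acid, (E)-p-coumaric acid and succinic anhydride.
- Enabling feature: each aryl ring carries the enoate carbon at C1′ and the phenol oxygen at C4′, so C3′–H and C5′–H are equivalent ortho positions. Oxygen passed from the C4′ oxygen to either one gives the same 3′,4′-dihydroxyphenyl ring.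
- Forward order: no ring is built (the cyclohexane and both benzene rings are bought). The sequence is carboxyl to allyl ester, O3/O5 to TBS ethers, O4 to allyl succinate, desilylation, O3/O5 to O-allyl-p-coumaroyl esters, one palladium deallylation, then the double ortho-hydroxylation.
- Stereochemistry: C1, C3, C4 and C5 come unchanged from (−)-quinic acid, because only O–acyl, O–Si and O–allyl bonds are made or broken and never a ring C–O bond. Both E alkenes come from (E)-p-coumaric acid.

Key step: step 9

Remark: IUPAC quinic acid numbering is used (C1 carries OH and CO2H; the oxygens on C1, C3 and C4 lie on one face of the ring, the C5 oxygen and the carboxyl carbon on the other). The target SMILES shows exactly this arrangement, so the target is a triester of natural (−)-quinic acid.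

**Route**

Step 1
Reactants: 1 (−)-quinic acid
Product: 2 allyl quinate
Conditions: Cs2CO3 (0.55 equiv), allyl bromide (1.2 equiv), DMF, rt
Reagents that add atoms: allyl bromide, C=CCBr
Why: SN2 O-alkylation of the carboxylate formed with Cs2CO3 (carboxylate-salt esterification) should esterify only the acid, since carbonate does not deprotonate the four hydroxyls and no stereocenter is touched.

Step 2
Reactants: 2 allyl quinate
Product: 3 allyl 3,5-bis-O-(tert-butyldimethylsilyl)quinate
Conditions: TBSCl (2.2 equiv), imidazole, DMF, 0 °C to rt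
Reagents that add atoms: tert-butyldimethylsilyl chloride, CC(C)(C)[Si](C)(C)Cl
Why: Imidazole-promoted silylation should take the two secondary hydroxyls that each have a CH2 neighbour (O3 and O5), after which the O4 hydroxyl is shielded between two silyloxy groups and the tertiary O1 carbinol is too hindered to react, a selectivity known for methyl quinate.

Step 3
Reactants: 4 succinic anhydride
Product: 5 mono-allyl succinate (4-(allyloxy)-4-oxobutanoic acid)
Conditions: allyl alcohol (1.2 equiv), DMAP (5 mol %), toluene, 80 °C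
Reagents that add atoms: allyl alcohol, C=CCO
Why: DMAP-catalysed alcoholysis of a cyclic anhydride should stop cleanly at the half ester because the carboxylic acid formed is not acylating.

Step 4
Reactants: 3 allyl 3,5-bis-O-(tert-butyldimethylsilyl)quinate; 5 mono-allyl succinate
Product: 6 allyl 4-O-[4-(allyloxy)-4-oxobutanoyl]-3,5-bis-O-(tert-butyldimethylsilyl)quinate
Conditions: 5 (2.5 equiv), DIC (2.5 equiv), DMAP (1 equiv), CH2Cl2, rt
Reagents that add atoms: none
Why: Steglich esterification through the acylpyridinium ion should acylate the only remaining secondary hydroxyl (equatorial O4), which is known to accept acyl-type electrophiles in 3,5-bis-silylated quinates, while the tertiary α-hydroxy ester carbinol at C1 does not compete.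

Step 5
Reactants: 6 allyl 4-O-[4-(allyloxy)-4-oxobutanoyl]-3,5-bis-O-(tert-butyldimethylsilyl)quinate
Product: 7 allyl 4-O-[4-(allyloxy)-4-oxobutanoyl]quinate (3,5-diol)
Conditions: HF·pyridine, pyridine/THF, 0 °C to rt; cold pH 7 buffer quench
Reagents that add atoms: none
Why: Fluoride cleavage of the two silyl ethers under buffered acidic conditions generates no alkoxide, so the O4 succinate should stay in place instead of migrating to O3 or O5, and allyl esters are inert to the reagent.

Step 6
Reactants: 8 (E)-p-coumaric acid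
Product: 10 (E)-4-(allyloxy)cinnamic acid, via allyl (E)-4-(allyloxy)cinnamate 9 (not isolated)
Conditions: allyl bromide (2.5 equiv), K2CO3, DMF, 50 °C; then NaOH, MeOH/H2O, 50 °C; HCl work-up
Reagents that add atoms: allyl bromide, C=CCBr; NaOH, [Na+].[OH-]
Why: Williamson etherification of the phenoxide with concurrent carboxylate alkylation, followed by saponification of the allyl ester only, should give the O-protected acid, since the aryl allyl ether and the E alkene are stable to hydroxide.

Step 7
Reactants: 7 allyl 4-O-[4-(allyloxy)-4-oxobutanoyl]quinate; 10 (E)-4-(allyloxy)cinnamic acid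
Product: 12 allyl 3,5-bis-O-[(E)-4-(allyloxy)cinnamoyl]-4-O-[4-(allyloxy)-4-oxobutanoyl]quinate, via (E)-4-(allyloxy)cinnamoyl chloride 11 (not isolated)
Conditions: 10 (2.6 equiv), (COCl)2, cat. DMF, CH2Cl2, 0 °C to rt, concentrate; then 7, pyridine, DMAP (0.2 equiv), CH2Cl2, 0 °C to rt
Reagents that add atoms: none
Why: DMAP-catalysed acylation with the acid chloride should esterify the equatorial O5 and axial O3 hydroxyls faster than the succinate can migrate, and with the acyl chloride limited to a small excess the tertiary O1 carbinol should remain free.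

Step 8
Reactants: 12 allyl 3,5-bis-O-[(E)-4-(allyloxy)cinnamoyl]-4-O-[4-(allyloxy)-4-oxobutanoyl]quinate
Product: 13 3,5-di-O-[(E)-p-coumaroyl]-4-O-succinylquinic acid
Conditions: Pd(PPh3)4 (10 mol %), morpholine (12 equiv), THF, rt, argon; 1 M HCl work-up, C18 chromatography
Reagents that add atoms: none
Why: In this Tsuji–Trost deallylation zerovalent palladium ionises both allyl esters and both aryl allyl ethers to π-allyl complexes that morpholine captures, which should free the two acids and two phenols in one operation without touching the cinnamate or succinate esters.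

Step 9
Reactants: 13 3,5-di-O-[(E)-p-coumaroyl]-4-O-succinylquinic acid
Product: 15 3,5-di-O-[(E)-caffeoyl]-4-O-succinylquinic acid, via bis-o-quinone 14 (not isolated)
Conditions: IBX (2.4 equiv), DMF, 0 °C to rt, dark; then aq. Na2S2O4, 0 °C; acidify to pH 3, C18 reversed-phase chromatography
Reagents that add atoms: 2-iodoxybenzoic acid (IBX), O=C1OI(=O)(O)c2ccccc12
Why: Each phenol oxygen displaces a hydroxyl ligand on the pentavalent iodine of IBX, the aryl–O–I species passes an iodine-bound oxygen to the adjacent ring carbon C3′ in a concerted shift that lowers iodine to the trivalent state, and the catechol iodinane so formed collapses to the o-quinone with release of 2-iodobenzoic acid (monovalent iodine); Na2S2O4 added to the same flask then reduces both quinones to catechols. The closest known reaction type is the IBX oxidation of 4-substituted phenols to o-quinones with reductive work-up, the established way from tyrosol-, tyrosine- and 4-hydroxystilbene-type phenols to their catechols. No ring is closed and no stereocenter is created, the four ring stereocenters being distant spectators. The step needs ortho-regioselectivity and chemoselectivity for the two phenols: oxygen can only be delivered through the O–I tether to a carbon next to C4′, the para position is blocked by the enoate, C3′ and C5′ are equivalent, and nothing else in 13 (tertiary carbinol, carboxylic acids, esters, enoate alkenes) should be oxidised by IBX at or below room temperature. Because the enoate makes these phenols less electron-rich than the usual substrates, a small excess of oxidant, dilution and reduction as soon as 13 is consumed are meant to keep the electrophilic quinone from adding nucleophiles or unreacted phenol.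

**Compound list**

1 | (−)-quinic acid | O[C@H]1[C@H](O)C[C@](O)(C(=O)O)C[C@H]1O | starting material
2 | allyl quinate (prop-2-enyl ester of 1) | O[C@H]1[C@H](O)C[C@](O)(C(=O)OCC=C)C[C@H]1O | intermediate
3 | allyl 3,5-bis-O-(tert-butyldimethylsilyl)quinate | O[C@H]1[C@H](O[Si](C)(C)C(C)(C)C)C[C@](O)(C(=O)OCC=C)C[C@H]1O[Si](C)(C)C(C)(C)C | intermediate
4 | succinic anhydride | O=C1CCC(=O)O1 | starting material
5 | mono-allyl succinate (4-(allyloxy)-4-oxobutanoic acid) | C=CCOC(=O)CCC(=O)O | intermediate
6 | allyl 4-O-[4-(allyloxy)-4-oxobutanoyl]-3,5-bis-O-(tert-butyldimethylsilyl)quinate | C=CCOC(=O)CCC(=O)O[C@H]1[C@H](O[Si](C)(C)C(C)(C)C)C[C@](O)(C(=O)OCC=C)C[C@H]1O[Si](C)(C)C(C)(C)C | intermediate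
7 | allyl 4-O-[4-(allyloxy)-4-oxobutanoyl]quinate (3-OH and 5-OH free) | C=CCOC(=O)CCC(=O)O[C@H]1[C@H](O)C[C@](O)(C(=O)OCC=C)C[C@H]1O | intermediate
8 | (E)-p-coumaric acid | OC(=O)/C=C/c1ccc(O)cc1 | starting material
9 | allyl (E)-4-(allyloxy)cinnamate | C=CCOC(=O)/C=C/c1ccc(OCC=C)cc1 | intermediate (not isolated)
10 | (E)-4-(allyloxy)cinnamic acid | OC(=O)/C=C/c1ccc(OCC=C)cc1 | intermediate
11 | (E)-4-(allyloxy)cinnamoyl chloride | ClC(=O)/C=C/c1ccc(OCC=C)cc1 | intermediate (not isolated)
12 | allyl 3,5-bis-O-[(E)-4-(allyloxy)cinnamoyl]-4-O-[4-(allyloxy)-4-oxobutanoyl]quinate | C=CCOC(=O)CCC(=O)O[C@H]1[C@H](OC(=O)/C=C/c2ccc(OCC=C)cc2)C[C@](O)(C(=O)OCC=C)C[C@H]1OC(=O)/C=C/c1ccc(OCC=C)cc1 | intermediate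
13 | 3,5-di-O-[(E)-p-coumaroyl]-4-O-succinylquinic acid | O=C(O)CCC(=O)O[C@H]1[C@H](OC(=O)/C=C/c2ccc(O)cc2)C[C@](O)(C(=O)O)C[C@H]1OC(=O)/C=C/c1ccc(O)cc1 | intermediate
14 | bis-o-quinone of 13 (each aryl ring a 4-substituted 1,2-benzoquinone) | O=C(O)CCC(=O)O[C@H]1[C@H](OC(=O)/C=C/C2=CC(=O)C(=O)C=C2)C[C@](O)(C(=O)O)C[C@H]1OC(=O)/C=C/C1=CC(=O)C(=O)C=C1 | intermediate (not isolated)
15 | 3,5-di-O-[(E)-caffeoyl]-4-O-succinylquinic acid | O=C(O)CCC(=O)O[C@H]1[C@H](OC(=O)/C=C/c2ccc(O)c(O)c2)C[C@](O)(C(=O)O)C[C@H]1OC(=O)/C=C/c1ccc(O)c(O)c1 | target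

**Count**

Total steps: 9. Longest linear sequence: 7 (steps 1, 2, 4, 5, 7, 8, 9 from 1); steps 3 and 6 prepare the two acyl donors.

**Steps most likely to fail**

1. Step 9. The enoate-deactivated phenols may exchange onto iodine and accept oxygen only slowly, so that oxidation stalls after one ring, while the quinone already formed decays by conjugate addition or oligomerisation before the reductant arrives. Fallback: the catechol oxygens are brought in with the acyl donor instead of by C–H oxygenation, setting out from diol 7. Commercial caffeic acid is per-allylated (allyl bromide, K2CO3, DMF) to allyl (E)-3,4-bis(allyloxy)cinnamate F1. This is saponified (NaOH, MeOH/H2O) to (E)-3,4-bis(allyloxy)cinnamic acid F2, which (COCl)2 with cat. DMF turns into (E)-3,4-bis(allyloxy)cinnamoyl chloride F3. Acylation of 7 under the conditions of step 7 would give allyl 3,5-bis-O-[(E)-3,4-bis(allyloxy)cinnamoyl]-4-O-[4-(allyloxy)-4-oxobutanoyl]quinate F4. Pd(PPh3)4 with 4-toluenesulfinic acid in degassed THF/MeOH then removes all six allyl groups without base, and the route is rejoined at target 15.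

2. Step 5. The O4 succinate may migrate to the newly freed O3 or O5 hydroxyl during deprotection, quench or chromatography, which would scramble the ester pattern. Fallback: the order of acylation is reversed behind an ether that cannot migrate, setting out from 3. 4-Methoxybenzyl 2,2,2-trichloroacetimidate with catalytic camphorsulfonic acid in CH2Cl2 should give allyl 3,5-bis-O-(tert-butyldimethylsilyl)-4-O-(4-methoxybenzyl)quinate F5. HF·pyridine then gives allyl 4-O-(4-methoxybenzyl)quinate F6, and acylation with 11 as in step 7 gives allyl 3,5-bis-O-[(E)-4-(allyloxy)cinnamoyl]-4-O-(4-methoxybenzyl)quinate F7. DDQ in CH2Cl2/pH 7 buffer frees O4 to give allyl 3,5-bis-O-[(E)-4-(allyloxy)cinnamoyl]quinate F8. Esterification of F8 with 5 (DIC, DMAP) returns to the route at 12.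

3. Step 7. Esterification of the axial, hydrogen-bonded O3 hydroxyl may be incomplete, and forcing it may acylate the tertiary O1 carbinol or let the succinate migrate under base. Fallback: the enoate units are built on the ring by condensation, setting out from 7. Meldrum's acid in toluene at 80–90 °C should open on both hydroxyls to give allyl 3,5-bis-O-(carboxyacetyl)-4-O-[4-(allyloxy)-4-oxobutanoyl]quinate F9. Knoevenagel–Doebner condensation with 4-hydroxybenzaldehyde (pyridine, cat. piperidine, 50 °C) with loss of CO2 would give allyl 3,5-di-O-[(E)-4-hydroxycinnamoyl]-4-O-[4-(allyloxy)-4-oxobutanoyl]quinate F10, with no phenol protection needed. Deallylation as in step 8 returns to the route at 13.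

**Further compounds**

F1 | step 9 | allyl (E)-3,4-bis(allyloxy)cinnamate | C=CCOC(=O)/C=C/c1ccc(OCC=C)c(OCC=C)c1
F2 | step 9 | (E)-3,4-bis(allyloxy)cinnamic acid | OC(=O)/C=C/c1ccc(OCC=C)c(OCC=C)c1
F3 | step 9 | (E)-3,4-bis(allyloxy)cinnamoyl chloride | ClC(=O)/C=C/c1ccc(OCC=C)c(OCC=C)c1
F4 | step 9 | allyl 3,5-bis-O-[(E)-3,4-bis(allyloxy)cinnamoyl]-4-O-[4-(allyloxy)-4-oxobutanoyl]quinate | C=CCOC(=O)CCC(=O)O[C@H]1[C@H](OC(=O)/C=C/c2ccc(OCC=C)c(OCC=C)c2)C[C@](O)(C(=O)OCC=C)C[C@H]1OC(=O)/C=C/c1ccc(OCC=C)c(OCC=C)c1
F5 | step 5 | allyl 3,5-bis-O-(tert-butyldimethylsilyl)-4-O-(4-methoxybenzyl)quinate | COc1ccc(CO[C@H]2[C@H](O[Si](C)(C)C(C)(C)C)C[C@](O)(C(=O)OCC=C)C[C@H]2O[Si](C)(C)C(C)(C)C)cc1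
F6 | step 5 | allyl 4-O-(4-methoxybenzyl)quinate | COc1ccc(CO[C@H]2[C@H](O)C[C@](O)(C(=O)OCC=C)C[C@H]2O)cc1
F7 | step 5 | allyl 3,5-bis-O-[(E)-4-(allyloxy)cinnamoyl]-4-O-(4-methoxybenzyl)quinate | COc1ccc(CO[C@H]2[C@H](OC(=O)/C=C/c3ccc(OCC=C)cc3)C[C@](O)(C(=O)OCC=C)C[C@H]2OC(=O)/C=C/c2ccc(OCC=C)cc2)cc1
F8 | step 5 | allyl 3,5-bis-O-[(E)-4-(allyloxy)cinnamoyl]quinate (4-OH free) | O[C@H]1[C@H](OC(=O)/C=C/c2ccc(OCC=C)cc2)C[C@](O)(C(=O)OCC=C)C[C@H]1OC(=O)/C=C/c1ccc(OCC=C)cc1
F9 | step 7 | allyl 3,5-bis-O-(carboxyacetyl)-4-O-[4-(allyloxy)-4-oxobutanoyl]quinate | C=CCOC(=O)CCC(=O)O[C@H]1[C@H](OC(=O)CC(=O)O)C[C@](O)(C(=O)OCC=C)C[C@H]1OC(=O)CC(=O)O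
F10 | step 7 | allyl 3,5-di-O-[(E)-4-hydroxycinnamoyl]-4-O-[4-(allyloxy)-4-oxobutanoyl]quinate | C=CCOC(=O)CCC(=O)O[C@H]1[C@H](OC(=O)/C=C/c2ccc(O)cc2)C[C@](O)(C(=O)OCC=C)C[C@H]1OC(=O)/C=C/c1ccc(O)cc1
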